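**Plan**

- **Cuts:** A benzyl group on the primary hydroxyl and a C2'=C3' double bond are first added back to the target. The side chain is then cut at C3–C1' and C2'=C3' in one operation. This gives a C3–H tetronic acid, the two carbons of Ph3P=C=C=O (C1', C2') and 11-methyldodecanal. The lactone is opened at O1–C2 and C3=C4, and the aldehyde chain at C10–C11.
- **Enabling feature:** C3 of the furan-2(5H)-one ring sits between the C2 lactone carbonyl and the C4 enol, so the C3–H compound is both a strong acid and a carbon nucleophile. The exocyclic ketone C1' with its neighbour C2' corresponds to a ketene unit. The C2/C4/C1' tricarbonyl can therefore be built without an activated fatty acid.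
- **Forward order:** The only ring (O1–C2–C3–C4–C5) is made first, from a serine-derived hydroxy ester and the cumulated ylide, and its enol is then freed. The iso-branched chain is made separately and joined in step 8. One hydrogenation finishes the synthesis.
- **Stereochemistry:** C5 (S) is the α-carbon of O-benzyl-L-serine. It is carried over by diazotisation with retention, and no later step breaks a bond at this carbon.

Key step: step 8

Assumption: all 3-acyl tetronic acids are drawn as the 4-hydroxy-3-acyl tautomer of the target SMILES. The enol tautomers interconvert freely and none of them involves C5.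

**Step 1**
Reactants: 1 O-benzyl-L-serine
Product: 2 (S)-3-(benzyloxy)-2-hydroxypropanoic acid
Conditions: NaNO2 (2 equiv), 1 M H2SO4, H2O/1,4-dioxane, 0 °C to rt
Reagents that add atoms: water, SMILES O
Why: Hydroxy-deamination of an α-amino acid by diazotisation goes with net retention, because the neighbouring carboxylate displaces N2 to form an α-lactone that water opens with a second inversion, so the L-serine centre is kept as (S) and the benzyl ether is inert to cold dilute acid.

**Step 2**
Reactants: 3 2-(trimethylsilyl)ethanol; 4 N,N'-diisopropylcarbodiimide
Product: 5 O-[2-(trimethylsilyl)ethyl]-N,N'-diisopropylisourea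
Conditions: CuCl (1 mol %), neat, rt; hexane, filtration through neutral alumina
Reagents that add atoms: none
Why: CuCl-catalysed addition of a primary alcohol across a carbodiimide is the standard O-alkylisourea synthesis, and neither partner has another reactive group.

**Step 3**
Reactants: 2 (S)-3-(benzyloxy)-2-hydroxypropanoic acid; 5 O-[2-(trimethylsilyl)ethyl]-N,N'-diisopropylisourea
Product: 6 2-(trimethylsilyl)ethyl (S)-3-(benzyloxy)-2-hydroxypropanoate
Conditions: 5 (1.5 equiv), THF, reflux; urea filtered off
Reagents that add atoms: none
Why: In this O-alkylisourea esterification only the carboxylic acid is acidic enough to protonate the isourea, and the carboxylate then takes over the activated silylethyl group, so the secondary hydroxyl stays free and no bond at the stereocentre is touched.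

**Step 4**
Reactants: 6 2-(trimethylsilyl)ethyl (S)-3-(benzyloxy)-2-hydroxypropanoate; 7 (triphenylphosphoranylidene)ketene
Product: 9 (S)-5-(benzyloxymethyl)-4-[2-(trimethylsilyl)ethoxy]furan-2(5H)-one, via ester ylide 8 (not isolated)
Conditions: 7 (1.1 equiv), THF, reflux
Reagents that add atoms: none
Why: In this domino addition/intramolecular Wittig olefination the hydroxyl adds to the C=C=O unit of 7 (O1–C2), and the ylide carbon of 8 then olefinates the adjacent ester carbonyl (C3=C4), which closes the five-membered ring under neutral conditions that should leave C5 intact.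

**Step 5**
Reactants: 9 (S)-5-(benzyloxymethyl)-4-[2-(trimethylsilyl)ethoxy]furan-2(5H)-one
Product: 10 (S)-5-(benzyloxymethyl)-4-hydroxyfuran-2(5H)-one
Conditions: TBAF·3H2O (1.5 equiv), THF, rt; 1 M HCl work-up
Reagents that add atoms: none
Why: In this fluoride-induced fragmentation of a 2-silylethyl group, attack at silicon releases ethene and the delocalised tetronate anion, which is orthogonal to the benzyl ether and, once the anion exists, removes the acidity of C5–H.

**Step 6**
Reactants: 11 10-bromodecan-1-ol; 12 isopropylmagnesium chloride
Product: 13 11-methyldodecan-1-ol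
Conditions: 12 (3 equiv, slow addition), Li2CuCl4 (3 mol %), NMP (4 equiv), THF, 0 °C to rt; 1 M HCl work-up
Reagents that add atoms: none
Why: This is a Kochi-type copper-catalysed sp3–sp3 cross-coupling of a Grignard reagent with a primary alkyl bromide, in which the first equivalent of 12 is spent on the hydroxyl proton and NMP holds back reduction and elimination with the secondary organometallic.

**Step 7**
Reactants: 13 11-methyldodecan-1-ol
Product: 14 11-methyldodecanal
Conditions: TEMPO (10 mol %), PhI(OAc)2 (1.1 equiv), CH2Cl2, rt
Reagents that add atoms: none
Why: This oxoammonium-mediated (TEMPO) oxidation of a primary alcohol stops at the aldehyde in the absence of water, and the saturated chain offers no other site of attack.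

**Step 8**
Reactants: 10 (S)-5-(benzyloxymethyl)-4-hydroxyfuran-2(5H)-one; 7 (triphenylphosphoranylidene)ketene; 14 11-methyldodecanal
Product: 17 (S)-5-(benzyloxymethyl)-4-hydroxy-3-[(E)-13-methyltetradec-2-enoyl]furan-2(5H)-one, via acyl ylide 15 (not isolated), via potassium ylide salt 16 (not isolated)
Conditions: 7 (1.0 equiv), THF, reflux; then KOtBu (1.05 equiv), rt; then 14 (1.2 equiv), reflux; 1 M HCl work-up
Reagents that add atoms: none
Why: The enol of 10, a vinylogous carboxylic acid, protonates the ylidic carbon of 7, and the tetronate then attacks the central carbon of the ketenylphosphonium ion through C3, forming C3–C1' and giving acyl ylide 15, which is too strongly stabilised by its internal enol hydrogen bond to olefinate. KOtBu removes that proton, and the anionic ylide 16 adds to aldehyde 14 and collapses through an oxaphosphetane to the C2'=C3' alkene and Ph3PO. The closest known reaction type is the 3-acylation of tetronic and tetramic acids with this cumulated ylide followed by base-triggered Wittig olefination of the 3-(phosphoranylideneacetyl) products, here telescoped into one flask. No ring closes and no stereocentre is created; the stabilised ylide should favour the E alkene, and the geometry is erased in step 9 in any case. The step needs acylation at C3 rather than O4, which the substrate secures because only the C-acyl product gains the chelated, fully conjugated tricarbonyl–ylide system, whereas an O4 adduct remains a reactive enol ester that can pass its acyl group on to C3. It also needs C5 to keep its configuration and the aldehyde to escape aldol chemistry, both secured because the alkoxide is consumed by the acidic proton of 15 before 14 is added and 7 is not used in excess, so the ring is present only as a delocalised anion in which C5–H is not acidic and benzyloxide cannot be expelled.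

**Step 9**
Reactants: 17 (S)-5-(benzyloxymethyl)-4-hydroxy-3-[(E)-13-methyltetradec-2-enoyl]furan-2(5H)-one
Product: 18 (S)-4-hydroxy-5-(hydroxymethyl)-3-(13-methyltetradecanoyl)furan-2(5H)-one
Conditions: H2 (1 atm), 10 % Pd/C, MeOH, rt; filtration through Celite
Reagents that add atoms: none
Why: Heterogeneous catalytic hydrogenation should saturate the disubstituted enone alkene and hydrogenolyse the primary benzyl ether in one operation, while the tetrasubstituted enolised C3=C4 bond and the chelated ketone resist reduction at one atmosphere and C5 is not involved.

**Compound list**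

1 | O-benzyl-L-serine | N[C@@H](COCc1ccccc1)C(=O)O | starting material
2 | (S)-3-(benzyloxy)-2-hydroxypropanoic acid | O[C@@H](COCc1ccccc1)C(=O)O | intermediate
3 | 2-(trimethylsilyl)ethanol | C[Si](C)(C)CCO | starting material
4 | N,N'-diisopropylcarbodiimide | CC(C)N=C=NC(C)C | starting material
5 | O-[2-(trimethylsilyl)ethyl]-N,N'-diisopropylisourea | CC(C)NC(=NC(C)C)OCC[Si](C)(C)C | intermediate
6 | 2-(trimethylsilyl)ethyl (S)-3-(benzyloxy)-2-hydroxypropanoate | O[C@@H](COCc1ccccc1)C(=O)OCC[Si](C)(C)C | intermediate
7 | (triphenylphosphoranylidene)ketene | O=C=C=P(c1ccccc1)(c1ccccc1)c1ccccc1 | starting material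
8 | 2-(trimethylsilyl)ethyl (S)-3-(benzyloxy)-2-[(triphenylphosphoranylidene)acetoxy]propanoate | C[Si](C)(C)CCOC(=O)[C@H](COCc1ccccc1)OC(=O)C=P(c1ccccc1)(c1ccccc1)c1ccccc1 | intermediate
9 | (S)-5-(benzyloxymethyl)-4-[2-(trimethylsilyl)ethoxy]furan-2(5H)-one | O=C1C=C(OCC[Si](C)(C)C)[C@H](COCc2ccccc2)O1 | intermediate
10 | (S)-5-(benzyloxymethyl)-4-hydroxyfuran-2(5H)-one | O=C1C=C(O)[C@H](COCc2ccccc2)O1 | intermediate
11 | 10-bromodecan-1-ol | OCCCCCCCCCCBr | starting material
12 | isopropylmagnesium chloride | CC(C)[Mg]Cl | starting material
13 | 11-methyldodecan-1-ol | CC(C)CCCCCCCCCCO | intermediate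
14 | 11-methyldodecanal | CC(C)CCCCCCCCCC=O | intermediate
15 | (S)-5-(benzyloxymethyl)-4-hydroxy-3-[(triphenylphosphoranylidene)acetyl]furan-2(5H)-one | O=C(C=P(c1ccccc1)(c1ccccc1)c1ccccc1)C1=C(O)[C@H](COCc2ccccc2)OC1=O | intermediate
16 | potassium 4-enolate of 15 | [K+].O=C(C=P(c1ccccc1)(c1ccccc1)c1ccccc1)C1=C([O-])[C@H](COCc2ccccc2)OC1=O | intermediate
17 | (S)-5-(benzyloxymethyl)-4-hydroxy-3-[(E)-13-methyltetradec-2-enoyl]furan-2(5H)-one | CC(C)CCCCCCCCC/C=C/C(=O)C1=C(O)[C@H](COCc2ccccc2)OC1=O | intermediate
18 | (S)-4-hydroxy-5-(hydroxymethyl)-3-(13-methyltetradecanoyl)furan-2(5H)-one | CC(C)CCCCCCCCCCCC(=O)C1=C(O)[C@H](CO)OC1=O | target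

**Step count**

- Total step count: 9
- Longest linear sequence: 6 (steps 1, 3, 4, 5, 8, 9)

**Steps most likely to fail**

**Step 8.** The olefination stage may stall, because even the anionic acyl ylide is a strongly stabilised ylide facing an enolisable aliphatic aldehyde. Aldol self-condensation and slow decay of the ylide could then overtake alkene formation. The fallback sets out from 14, with 10 as coupling partner, and rejoins the route at 18. It puts the two extra carbons on the chain first and brings the acyl group in as a fatty acid.
- Doebner–Knoevenagel condensation of 14 with malonic acid (pyridine, cat. piperidine, heat) should give (E)-13-methyltetradec-2-enoic acid F1.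
- Hydrogenation (H2, Pd/C, EtOAc) gives 13-methyltetradecanoic acid F2.
- DCC/DMAP coupling of F2 with 10 in CH2Cl2 forms the enol ester (S)-2-(benzyloxymethyl)-5-oxo-2,5-dihydrofuran-3-yl 13-methyltetradecanoate F3.
- Excess DMAP and Et3N carry this on in the same flask by O4-to-C3 acyl migration to (S)-5-(benzyloxymethyl)-4-hydroxy-3-(13-methyltetradecanoyl)furan-2(5H)-one F4.
- Hydrogenolysis of the benzyl ether under the conditions of step 9 then delivers 18.

**Step 4.** Ring closure onto the ester carbonyl may be sluggish. Prolonged heating, or the basic fluoride of step 5, could then erode the configuration at C5 or trigger β-elimination of the benzyloxy group. The fallback sets out from 6 and rejoins at 10, bypassing 9. It closes the ring by C3–C4 bond formation through an ester enolate instead of a Wittig reaction.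
- Acetylation of 6 (Ac2O, pyridine, cat. DMAP) gives 2-(trimethylsilyl)ethyl (S)-2-acetoxy-3-(benzyloxy)propanoate F5.
- LiN(SiMe3)2 (2.2 equiv) in THF at −78 °C then induces Dieckmann cyclisation of the acetate enolate onto the silylethyl ester.
- This expels the alkoxide and gives 10 directly on acidification, so step 5 is no longer needed.

**Step 6.** The secondary Grignard reagent may reduce or eliminate the bromide, or homocouple, faster than it cross-couples. The aggregated magnesium alkoxide of the unprotected alcohol may also slow the copper cycle. The fallback sets out from 11 and rejoins at 13. It makes the C10–C11 bond as an alkene by Wittig chemistry instead of sp3–sp3 coupling.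
- Heating 11 with PPh3 in MeCN gives (10-hydroxydecyl)triphenylphosphonium bromide F6.
- NaN(SiMe3)2 (2.1 equiv) in THF followed by acetone should give 11-methyldodec-10-en-1-ol F7.
- Hydrogenation (H2, Pd/C, EtOAc) then gives 13.

**Further compounds**

F1 | step 8 | (E)-13-methyltetradec-2-enoic acid | CC(C)CCCCCCCCC/C=C/C(=O)O
F2 | step 8 | 13-methyltetradecanoic acid | CC(C)CCCCCCCCCCCC(=O)O
F3 | step 8 | (S)-2-(benzyloxymethyl)-5-oxo-2,5-dihydrofuran-3-yl 13-methyltetradecanoate | CC(C)CCCCCCCCCCCC(=O)OC1=CC(=O)O[C@H]1COCc2ccccc2
F4 | step 8 | (S)-5-(benzyloxymethyl)-4-hydroxy-3-(13-methyltetradecanoyl)furan-2(5H)-one | CC(C)CCCCCCCCCCCC(=O)C1=C(O)[C@H](COCc2ccccc2)OC1=O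
F5 | step 4 | 2-(trimethylsilyl)ethyl (S)-2-acetoxy-3-(benzyloxy)propanoate | CC(=O)O[C@@H](COCc1ccccc1)C(=O)OCC[Si](C)(C)C
F6 | step 6 | (10-hydroxydecyl)triphenylphosphonium bromide | [Br-].OCCCCCCCCCC[P+](c1ccccc1)(c1ccccc1)c1ccccc1
F7 | step 6 | 11-methyldodec-10-en-1-ol | CC(C)=CCCCCCCCCCO
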